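**Retrosynthetic overview**

1. The C8 ester is cut back to the 8-epi alcohol, to be joined with (R)-2-methylbutanoic acid under Mitsunobu inversion; the C3 acetate comes from a PMB ether.
2. The key disconnection is C6–C7. The 10-membered carbocycle and the lactone open together to an acyclic (4Z)-enal carrying a 2-(bromomethyl)acrylate. Closure is an intramolecular chromium-mediated allylation, the polarity-reversed copy of the biosynthetic C1–C10 cyclization of a farnesyl chain.
3. Enabling feature: the lactone ring O–C6–C7–C11(=C13)–C12(=O) is the retron of a 2-(methoxycarbonyl)allyl metal that adds through C7 to a C6 aldehyde. The 4Z alkene and the cis-1,10-epoxide are turn elements that bring C6 and C7 together.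
4. Chain assembly: C3–C4 by asymmetric alkenylchromium addition, C7–C8 by asymmetric zinc alkynylation, the Z C1=C10 alkene by iron-catalysed carbomethylation of a hex-3-yne, the epoxide by Shi epoxidation.
5. Ring order: epoxide on the open chain (step 13), then carbocycle and γ-lactone together (step 17).

Key step: step 17

Remark: germacrane numbering is used for locants in the text (C6 = aldehyde/lactone carbinol carbon, C7 = ring-fusion carbon, C12 = lactone carbonyl, C13 = exocyclic methylene); systematic chain names carry their own locants.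
Remark: the new C6–C7 bond is expected to form anti to the C8 silyloxy group, so the chain is built with C8 epimeric to the target (8R) and C8 is inverted in the last step.
Remark: C3 and C8 are set by catalyst control; the ligand enantiomer is the one that delivers the stated configuration.

Step 1
Reactants: 1 but-2-yn-1-ol
Product: 3 (Z)-3-iodobut-2-en-1-ol, via alkenylalanate 2 (not isolated)
Conditions: NaAlH2(OCH2CH2OMe)2 (Red-Al), THF, 0 °C → rt; then I2, −78 → 0 °C
Reagents that add atoms: iodine, II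
Why: Hydroxyl-directed trans-hydroalumination of the propargylic alcohol should place aluminium on the distal alkyne carbon in the cyclic alanate 2, and iodinolysis with retention should give the Z iodide (I cis to CH2OH).

Step 2
Reactants: 3 (Z)-3-iodobut-2-en-1-ol
Product: 4 tert-butyl{[(Z)-3-iodobut-2-en-1-yl]oxy}dimethylsilane
Conditions: TBSCl, imidazole, DMF, rt
Reagents that add atoms: tert-butyldimethylsilyl chloride, CC(C)(C)[Si](C)(C)Cl
Why: Imidazole-mediated silylation of a primary alcohol (silyl ether formation) should proceed without touching the alkenyl iodide.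

Step 3
Reactants: 5 but-3-yn-1-ol
Product: 6 triethyl(but-3-yn-1-yloxy)silane
Conditions: TESCl, imidazole, CH2Cl2, 0 °C
Reagents that add atoms: chlorotriethylsilane, CC[Si](Cl)(CC)CC
Why: Silyl ether formation; the primary TES ether is chosen because it can later be oxidized directly to the aldehyde (step 9).

Step 4
Reactants: 6 triethyl(but-3-yn-1-yloxy)silane; 7 oxirane
Product: 9 6-(triethylsilyloxy)hex-3-yn-1-ol, via lithium acetylide 8 (not isolated)
Conditions: n-BuLi, THF, −78 °C; then BF3·OEt2, oxirane, −78 °C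
Reagents that add atoms: none
Why: BF3-promoted opening of the epoxide by the alkynyllithium (epoxide alkynylation) should add two carbons and free the hydroxyl that directs step 5.

Step 5
Reactants: 9 6-(triethylsilyloxy)hex-3-yn-1-ol
Product: 10 (Z)-4-methyl-6-(triethylsilyloxy)hex-3-en-1-ol
Conditions: MeMgBr (5 equiv), Fe(acac)3 (15 mol%), THF, 0 °C; aq NH4Cl
Reagents that add atoms: methylmagnesium bromide, C[Mg]Br
Why: Alkoxide-directed iron-catalysed syn-carbomagnesiation of the homopropargylic alcohol should deliver methyl to the distal alkyne carbon and magnesium to the proximal one in a chelate, and protonolysis with retention should give the Z trisubstituted alkene (C1=C10).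

Step 6
Reactants: 10 (Z)-4-methyl-6-(triethylsilyloxy)hex-3-en-1-ol
Product: 11 (Z)-4-methyl-6-(triethylsilyloxy)hex-3-enal
Conditions: Dess–Martin periodinane, pyridine, CH2Cl2, 0 °C; used crude
Reagents that add atoms: none
Why: Dess–Martin oxidation under buffered, non-basic conditions should give the β,γ-unsaturated aldehyde without migration of the alkene into conjugation.

Step 7
Reactants: 11 (Z)-4-methyl-6-(triethylsilyloxy)hex-3-enal; 4 tert-butyl{[(Z)-3-iodobut-2-en-1-yl]oxy}dimethylsilane
Product: 12 (2Z,4R,6Z)-1-(tert-butyldimethylsilyloxy)-3,7-dimethyl-9-(triethylsilyloxy)nona-2,6-dien-4-ol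
Conditions: CrCl2 (4 equiv), NiCl2 (5 mol%), chiral 2-(oxazolin-2-yl)aryl sulfonamide ligand (enantiomer giving 4R), Et3N, THF, rt
Reagents that add atoms: none
Why: Nozaki–Hiyama–Kishi coupling: nickel-catalysed formation of the alkenylchromium from 4 with retention of the Z geometry and its addition to the aldehyde under neutral conditions, with the chiral sulfonamide ligand on chromium setting C3 (C4 of the chain name) as R by reagent control.

Step 8
Reactants: 12 (2Z,4R,6Z)-1-(tert-butyldimethylsilyloxy)-3,7-dimethyl-9-(triethylsilyloxy)nona-2,6-dien-4-ol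
Product: 13 (2Z,4R,6Z)-1-(tert-butyldimethylsilyloxy)-4-(4-methoxybenzyloxy)-3,7-dimethyl-9-(triethylsilyloxy)nona-2,6-diene
Conditions: NaH, 4-methoxybenzyl chloride, Bu4NI (cat.), DMF, 0 °C
Reagents that add atoms: 4-methoxybenzyl chloride, COc1ccc(CCl)cc1
Why: Williamson etherification of the secondary allylic alkoxide; the PMB ether should survive the hydride, fluoride and chromium steps and is removed oxidatively in step 18.

Step 9
Reactants: 13 (2Z,4R,6Z)-1-(tert-butyldimethylsilyloxy)-4-(4-methoxybenzyloxy)-3,7-dimethyl-9-(triethylsilyloxy)nona-2,6-diene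
Product: 14 (3Z,6R,7Z)-9-(tert-butyldimethylsilyloxy)-6-(4-methoxybenzyloxy)-3,7-dimethylnona-3,7-dienal
Conditions: (COCl)2, DMSO, CH2Cl2, −78 → −40 °C; then Et3N, −78 → 0 °C; used crude
Reagents that add atoms: none
Why: Swern oxidation applied directly to the primary triethylsilyl ether, which the chlorosulfonium reagent cleaves and oxidizes in one flask while the TBS and PMB ethers stay.

Step 10
Reactants: 14 (3Z,6R,7Z)-9-(tert-butyldimethylsilyloxy)-6-(4-methoxybenzyloxy)-3,7-dimethylnona-3,7-dienal; 15 methyl prop-2-ynoate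
Product: 16 methyl (4R,6Z,9R,10Z)-12-(tert-butyldimethylsilyloxy)-4-hydroxy-9-(4-methoxybenzyloxy)-6,10-dimethyldodeca-6,10-dien-2-ynoate
Conditions: Me2Zn, ProPhenol ligand (10 mol%, enantiomer giving 4R), Ph3PO (20 mol%), toluene, 4 °C
Reagents that add atoms: none
Why: Catalytic asymmetric alkynylation of the aldehyde with the zinc acetylide of methyl propiolate (dinuclear zinc–ProPhenol catalyst), the ligand setting C8 (C4 of the chain name) as R, the epimer needed for the later inversion.

Step 11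
Reactants: 16 methyl (4R,6Z,9R,10Z)-12-(tert-butyldimethylsilyloxy)-4-hydroxy-9-(4-methoxybenzyloxy)-6,10-dimethyldodeca-6,10-dien-2-ynoate
Product: 17 methyl (4R,6Z,9R,10Z)-4,12-bis(tert-butyldimethylsilyloxy)-9-(4-methoxybenzyloxy)-6,10-dimethyldodeca-6,10-dien-2-ynoate
Conditions: TBSCl, imidazole, DMF, rt
Reagents that add atoms: tert-butyldimethylsilyl chloride, CC(C)(C)[Si](C)(C)Cl
Why: Silylation of the propargylic alcohol; the TBS ether is a poor leaving group, which should suppress 1,4-elimination in the key step.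

Step 12
Reactants: 17 methyl (4R,6Z,9R,10Z)-4,12-bis(tert-butyldimethylsilyloxy)-9-(4-methoxybenzyloxy)-6,10-dimethyldodeca-6,10-dien-2-ynoate
Product: 19 methyl (2Z,4R,6Z,9R,10Z)-4,12-bis(tert-butyldimethylsilyloxy)-2-(hydroxymethyl)-9-(4-methoxybenzyloxy)-6,10-dimethyldodeca-2,6,10-trienoate, via alkenylalane 18 (not isolated)
Conditions: i-Bu2AlH, HMPA, THF, 0 °C; then CH2O (gas), −20 °C → rt; aq potassium sodium tartrate
Reagents that add atoms: formaldehyde, C=O
Why: 1,4-Hydroalumination of the ynoate (syn addition, H to C7 and Al to C11) and aldol-type trapping of the alkenylalane with formaldehyde with retention should put C8 cis to CO2Me and install C13 as CH2OH.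

Step 13
Reactants: 19 methyl (2Z,4R,6Z,9R,10Z)-4,12-bis(tert-butyldimethylsilyloxy)-2-(hydroxymethyl)-9-(4-methoxybenzyloxy)-6,10-dimethyldodeca-2,6,10-trienoate
Product: 20 methyl (2Z,4R,6S,7R,9R,10Z)-4,12-bis(tert-butyldimethylsilyloxy)-6,7-epoxy-2-(hydroxymethyl)-9-(4-methoxybenzyloxy)-6,10-dimethyldodeca-2,10-dienoate
Conditions: D-fructose-derived Shi ketone (30 mol%), Oxone (2KHSO5·KHSO4·K2SO4), K2CO3, Bu4NHSO4, MeCN/dimethoxymethane/aq buffer, 0 °C
Reagents that add atoms: potassium peroxymonosulfate (from Oxone), [K+].[O-]S(=O)(=O)OO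
Why: Shi asymmetric epoxidation: the chiral dioxirane should attack only the most electron-rich alkene C1=C10 (C4=C5 is deactivated by two allylic C–O bonds, C7=C11 by the ester) through the spiro transition state, so the catalyst sets C1 as R and, with the Z geometry, C10 as S (cis-epoxide).

Step 14
Reactants: 20 methyl (2Z,4R,6S,7R,9R,10Z)-4,12-bis(tert-butyldimethylsilyloxy)-6,7-epoxy-2-(hydroxymethyl)-9-(4-methoxybenzyloxy)-6,10-dimethyldodeca-2,10-dienoate
Product: 21 methyl (2Z,4R,6S,7R,9R,10Z)-4-(tert-butyldimethylsilyloxy)-6,7-epoxy-12-hydroxy-2-(hydroxymethyl)-9-(4-methoxybenzyloxy)-6,10-dimethyldodeca-2,10-dienoate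
Conditions: HF·pyridine, pyridine, THF, 0 °C
Reagents that add atoms: none
Why: Fluoride desilylation should be faster at the unhindered primary allylic TBS ether than at the secondary C8 TBS ether, and the pyridine buffer protects the epoxide.

Step 15
Reactants: 21 methyl (2Z,4R,6S,7R,9R,10Z)-4-(tert-butyldimethylsilyloxy)-6,7-epoxy-12-hydroxy-2-(hydroxymethyl)-9-(4-methoxybenzyloxy)-6,10-dimethyldodeca-2,10-dienoate
Product: 22 methyl (2Z,4R,6S,7R,9R,10Z)-4-(tert-butyldimethylsilyloxy)-6,7-epoxy-2-(hydroxymethyl)-9-(4-methoxybenzyloxy)-6,10-dimethyl-12-oxododeca-2,10-dienoate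
Conditions: MnO2, CH2Cl2, rt
Reagents that add atoms: none
Why: MnO2 allylic oxidation should take the electron-rich C6 allylic alcohol to the Z enal under neutral conditions, while the hydroxymethyl group on the electron-poor acrylate reacts much more slowly.

Step 16
Reactants: 22 methyl (2Z,4R,6S,7R,9R,10Z)-4-(tert-butyldimethylsilyloxy)-6,7-epoxy-2-(hydroxymethyl)-9-(4-methoxybenzyloxy)-6,10-dimethyl-12-oxododeca-2,10-dienoate
Product: 23 methyl (2E,4R,6S,7R,9R,10Z)-2-(bromomethyl)-4-(tert-butyldimethylsilyloxy)-6,7-epoxy-9-(4-methoxybenzyloxy)-6,10-dimethyl-12-oxododeca-2,10-dienoate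
Conditions: Ph3P, N-bromosuccinimide (premixed), CH2Cl2, −30 °C
Reagents that add atoms: N-bromosuccinimide, O=C1CCC(=O)N1Br
Why: Appel-type bromination with the preformed phosphine/N-bromosuccinimide adduct should convert the primary allylic alcohol to the bromide by SN2, without base and without free phosphine that could isomerize the enal (the alkene geometry is unchanged; the descriptor becomes E by priority).

Step 17
Reactants: 23 methyl (2E,4R,6S,7R,9R,10Z)-2-(bromomethyl)-4-(tert-butyldimethylsilyloxy)-6,7-epoxy-9-(4-methoxybenzyloxy)-6,10-dimethyl-12-oxododeca-2,10-dienoate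
Product: 26 (1R,3R,6S,7R,8R,10S,4Z)-8-(tert-butyldimethylsilyloxy)-1,10-epoxy-3-(4-methoxybenzyloxy)germacra-4,11(13)-dien-12,6-olide, via allylchromium species 24 (not isolated), via hydroxy ester 25 (not isolated)
Conditions: CrCl2 (8 equiv), DMF, slow addition of 23 (final 2 mM), rt; then 45 °C; aq NH4Cl
Reagents that add atoms: none
Why: Two equivalents of CrCl2 should reduce the allylic C13–Br bond to the allylchromium species 24 (trivalent chromium), which adds through its γ-carbon C7 to the C6 aldehyde in a closed six-membered chair transition state (SE2′) to give the chromium alkoxide of 25; on warming the alkoxide attacks the C12 methyl ester and closes the lactone. The closest known reaction type is the intramolecular Nozaki–Hiyama–Kishi (Barbier-type) 2-(alkoxycarbonyl)allylation used to close germacranolide and cembranolide carbocycles together with their α-methylene lactones, and the closure is the polarity-reversed copy of the C1–C10 cyclization of a farnesyl chain in germacrane biosynthesis. The 10-membered carbocycle closes in a 10-exo-trig mode at the C6 carbonyl (C11 stays outside the bond formed and becomes C11=C13), and the lactone closes by a 5-exo-trig acyl substitution. C6 and C7 are set relative to each other by the chair, in which C5 and C8 are both equatorial because C8 is trans to CH2Cr in the (E)-bromide, giving the anti (6,7-trans) arrangement. The face of C7 is set by C8, whose hydrogen eclipses C7=C11 to avoid 1,3-allylic strain with CO2Me, so that the aldehyde enters anti to the silyloxy group while C9 stays gauche on the side of the forming ring. The step needs γ- over α-attack (the α-mode would give a 12-membered ring and has no cyclic transition state), cyclization over oligomerization (slow addition at high dilution, helped by the two cis turn elements C4=C5 and the 1,10-epoxide) and chemoselectivity for the allylic bromide (divalent chromium should leave epoxide, ester, ethers and enal untouched).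

Step 18
Reactants: 26 (1R,3R,6S,7R,8R,10S,4Z)-8-(tert-butyldimethylsilyloxy)-1,10-epoxy-3-(4-methoxybenzyloxy)germacra-4,11(13)-dien-12,6-olide
Product: 27 (1R,3R,6S,7R,8R,10S,4Z)-8-(tert-butyldimethylsilyloxy)-1,10-epoxy-3-hydroxygermacra-4,11(13)-dien-12,6-olide
Conditions: DDQ, CH2Cl2/pH 7 buffer, 0 °C
Reagents that add atoms: none
Why: Oxidative cleavage of the PMB ether (benzylic hydride abstraction by DDQ, hydrolysis of the oxocarbenium ion) should free the C3 hydroxyl without touching silyl ether, epoxide or lactone.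

Step 19
Reactants: 27 (1R,3R,6S,7R,8R,10S,4Z)-8-(tert-butyldimethylsilyloxy)-1,10-epoxy-3-hydroxygermacra-4,11(13)-dien-12,6-olide
Product: 28 (1R,3R,6S,7R,8R,10S,4Z)-3-acetoxy-8-(tert-butyldimethylsilyloxy)-1,10-epoxygermacra-4,11(13)-dien-12,6-olide
Conditions: Ac2O, pyridine, DMAP (cat.), CH2Cl2, 0 °C
Reagents that add atoms: acetic anhydride, CC(=O)OC(C)=O
Why: DMAP-catalysed acylation of the secondary allylic alcohol, with retention at C3.

Step 20
Reactants: 28 (1R,3R,6S,7R,8R,10S,4Z)-3-acetoxy-8-(tert-butyldimethylsilyloxy)-1,10-epoxygermacra-4,11(13)-dien-12,6-olide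
Product: 29 (1R,3R,6S,7S,8R,10S,4Z)-3-acetoxy-1,10-epoxy-8-hydroxygermacra-4,11(13)-dien-12,6-olide
Conditions: HF·pyridine, THF, 0 °C → rt
Reagents that add atoms: none
Why: Fluoride cleavage of the secondary TBS ether under non-basic conditions, which should avoid translactonization and conjugate addition to the methylene lactone (the C7 descriptor changes by priority only).

Step 21
Reactants: 29 (1R,3R,6S,7S,8R,10S,4Z)-3-acetoxy-1,10-epoxy-8-hydroxygermacra-4,11(13)-dien-12,6-olide; 30 (R)-2-methylbutanoic acid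
Product: 31 (1R,3R,6S,7S,8S,10S,4Z)-3-acetoxy-1,10-epoxy-8-[(R)-2-methylbutanoyloxy]germacra-4,11(13)-dien-12,6-olide (CNP0340603.1)
Conditions: Ph3P, DIAD, toluene, 0 °C → rt
Reagents that add atoms: none
Why: Mitsunobu esterification: the alkoxyphosphonium ion of the 8R alcohol should be displaced by the carboxylate with inversion, which sets C8 as S and installs the side chain without touching its own stereocentre.

**Compound list**

1 | but-2-yn-1-ol | CC#CCO | starting material
2 | sodium 2,2-bis(2-methoxyethoxy)-3-methyl-2,5-dihydro-1,2-oxaaluminol-2-uide (cyclic alkenylalanate) | [Na+].CC1=CCO[Al-]1(OCCOC)OCCOC | intermediate (not isolated)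
3 | (Z)-3-iodobut-2-en-1-ol | C/C(I)=C/CO | intermediate
4 | tert-butyl{[(Z)-3-iodobut-2-en-1-yl]oxy}dimethylsilane | C/C(I)=C/CO[Si](C)(C)C(C)(C)C | intermediate
5 | but-3-yn-1-ol | C#CCCO | starting material
6 | triethyl(but-3-yn-1-yloxy)silane | C#CCCO[Si](CC)(CC)CC | intermediate
7 | oxirane | C1CO1 | starting material
8 | [4-(triethylsilyloxy)but-1-yn-1-yl]lithium | [Li]C#CCCO[Si](CC)(CC)CC | intermediate (not isolated)
9 | 6-(triethylsilyloxy)hex-3-yn-1-ol | OCCC#CCCO[Si](CC)(CC)CC | intermediate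
10 | (Z)-4-methyl-6-(triethylsilyloxy)hex-3-en-1-ol | OCC/C=C(/C)CCO[Si](CC)(CC)CC | intermediate
11 | (Z)-4-methyl-6-(triethylsilyloxy)hex-3-enal | O=CC/C=C(/C)CCO[Si](CC)(CC)CC | intermediate
12 | (2Z,4R,6Z)-1-(tert-butyldimethylsilyloxy)-3,7-dimethyl-9-(triethylsilyloxy)nona-2,6-dien-4-ol | CC(C)(C)[Si](C)(C)OC/C=C(/C)[C@H](O)C/C=C(/C)CCO[Si](CC)(CC)CC | intermediate
13 | (2Z,4R,6Z)-1-(tert-butyldimethylsilyloxy)-4-(4-methoxybenzyloxy)-3,7-dimethyl-9-(triethylsilyloxy)nona-2,6-diene | CC(C)(C)[Si](C)(C)OC/C=C(/C)[C@H](OCc1ccc(OC)cc1)C/C=C(/C)CCO[Si](CC)(CC)CC | intermediate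
14 | (3Z,6R,7Z)-9-(tert-butyldimethylsilyloxy)-6-(4-methoxybenzyloxy)-3,7-dimethylnona-3,7-dienal | CC(C)(C)[Si](C)(C)OC/C=C(/C)[C@H](OCc1ccc(OC)cc1)C/C=C(/C)CC=O | intermediate
15 | methyl prop-2-ynoate | C#CC(=O)OC | starting material
16 | methyl (4R,6Z,9R,10Z)-12-(tert-butyldimethylsilyloxy)-4-hydroxy-9-(4-methoxybenzyloxy)-6,10-dimethyldodeca-6,10-dien-2-ynoate | CC(C)(C)[Si](C)(C)OC/C=C(/C)[C@H](OCc1ccc(OC)cc1)C/C=C(/C)C[C@@H](O)C#CC(=O)OC | intermediate
17 | methyl (4R,6Z,9R,10Z)-4,12-bis(tert-butyldimethylsilyloxy)-9-(4-methoxybenzyloxy)-6,10-dimethyldodeca-6,10-dien-2-ynoate | CC(C)(C)[Si](C)(C)OC/C=C(/C)[C@H](OCc1ccc(OC)cc1)C/C=C(/C)C[C@@H](O[Si](C)(C)C(C)(C)C)C#CC(=O)OC | intermediate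
18 | alkenylalane: 17 after syn addition of H (C3) and Al(i-Bu)2 (C2), C4 cis to CO2Me | CC(C)(C)[Si](C)(C)OC/C=C(/C)[C@H](OCc1ccc(OC)cc1)C/C=C(/C)C[C@@H](O[Si](C)(C)C(C)(C)C)/C=C(/[Al](CC(C)C)CC(C)C)C(=O)OC | intermediate (not isolated)
19 | methyl (2Z,4R,6Z,9R,10Z)-4,12-bis(tert-butyldimethylsilyloxy)-2-(hydroxymethyl)-9-(4-methoxybenzyloxy)-6,10-dimethyldodeca-2,6,10-trienoate | CC(C)(C)[Si](C)(C)OC/C=C(/C)[C@H](OCc1ccc(OC)cc1)C/C=C(/C)C[C@@H](O[Si](C)(C)C(C)(C)C)/C=C(/CO)C(=O)OC | intermediate
20 | methyl (2Z,4R,6S,7R,9R,10Z)-4,12-bis(tert-butyldimethylsilyloxy)-6,7-epoxy-2-(hydroxymethyl)-9-(4-methoxybenzyloxy)-6,10-dimethyldodeca-2,10-dienoate | CC(C)(C)[Si](C)(C)OC/C=C(/C)[C@H](OCc1ccc(OC)cc1)C[C@H]2O[C@@]2(C)C[C@@H](O[Si](C)(C)C(C)(C)C)/C=C(/CO)C(=O)OC | intermediate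
21 | methyl (2Z,4R,6S,7R,9R,10Z)-4-(tert-butyldimethylsilyloxy)-6,7-epoxy-12-hydroxy-2-(hydroxymethyl)-9-(4-methoxybenzyloxy)-6,10-dimethyldodeca-2,10-dienoate | OC/C=C(/C)[C@H](OCc1ccc(OC)cc1)C[C@H]2O[C@@]2(C)C[C@@H](O[Si](C)(C)C(C)(C)C)/C=C(/CO)C(=O)OC | intermediate
22 | methyl (2Z,4R,6S,7R,9R,10Z)-4-(tert-butyldimethylsilyloxy)-6,7-epoxy-2-(hydroxymethyl)-9-(4-methoxybenzyloxy)-6,10-dimethyl-12-oxododeca-2,10-dienoate | O=C/C=C(/C)[C@H](OCc1ccc(OC)cc1)C[C@H]2O[C@@]2(C)C[C@@H](O[Si](C)(C)C(C)(C)C)/C=C(/CO)C(=O)OC | intermediate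
23 | methyl (2E,4R,6S,7R,9R,10Z)-2-(bromomethyl)-4-(tert-butyldimethylsilyloxy)-6,7-epoxy-9-(4-methoxybenzyloxy)-6,10-dimethyl-12-oxododeca-2,10-dienoate | O=C/C=C(/C)[C@H](OCc1ccc(OC)cc1)C[C@H]2O[C@@]2(C)C[C@@H](O[Si](C)(C)C(C)(C)C)/C=C(/CBr)C(=O)OC | intermediate
24 | allylchromium dichloride derived from 23 (CrCl2 on C13, trivalent chromium) | O=C/C=C(/C)[C@H](OCc1ccc(OC)cc1)C[C@H]2O[C@@]2(C)C[C@@H](O[Si](C)(C)C(C)(C)C)/C=C(/C[Cr](Cl)Cl)C(=O)OC | intermediate (not isolated)
25 | methyl 2-[(1R,3R,6S,7R,8R,10S,4Z)-8-(tert-butyldimethylsilyloxy)-1,10-epoxy-6-hydroxy-3-(4-methoxybenzyloxy)germacr-4-en-7-yl]acrylate (hydroxy ester, formed as its chromium alkoxide) | C=C(C(=O)OC)[C@@H]1[C@@H](O)/C=C(/C)[C@H](OCc2ccc(OC)cc2)C[C@H]3O[C@@]3(C)C[C@H]1O[Si](C)(C)C(C)(C)C | intermediate (not isolated)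
26 | (1R,3R,6S,7R,8R,10S,4Z)-8-(tert-butyldimethylsilyloxy)-1,10-epoxy-3-(4-methoxybenzyloxy)germacra-4,11(13)-dien-12,6-olide | C=C1C(=O)O[C@H]2/C=C(/C)[C@H](OCc4ccc(OC)cc4)C[C@H]3O[C@@]3(C)C[C@@H](O[Si](C)(C)C(C)(C)C)[C@H]12 | intermediate
27 | (1R,3R,6S,7R,8R,10S,4Z)-8-(tert-butyldimethylsilyloxy)-1,10-epoxy-3-hydroxygermacra-4,11(13)-dien-12,6-olide | C=C1C(=O)O[C@H]2/C=C(/C)[C@H](O)C[C@H]3O[C@@]3(C)C[C@@H](O[Si](C)(C)C(C)(C)C)[C@H]12 | intermediate
28 | (1R,3R,6S,7R,8R,10S,4Z)-3-acetoxy-8-(tert-butyldimethylsilyloxy)-1,10-epoxygermacra-4,11(13)-dien-12,6-olide | C=C1C(=O)O[C@H]2/C=C(/C)[C@H](OC(C)=O)C[C@H]3O[C@@]3(C)C[C@@H](O[Si](C)(C)C(C)(C)C)[C@H]12 | intermediate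
29 | (1R,3R,6S,7S,8R,10S,4Z)-3-acetoxy-1,10-epoxy-8-hydroxygermacra-4,11(13)-dien-12,6-olide | C=C1C(=O)O[C@H]2/C=C(/C)[C@H](OC(C)=O)C[C@H]3O[C@@]3(C)C[C@@H](O)[C@H]12 | intermediate
30 | (R)-2-methylbutanoic acid | CC[C@@H](C)C(=O)O | starting material
31 | (1R,3R,6S,7S,8S,10S,4Z)-3-acetoxy-1,10-epoxy-8-[(R)-2-methylbutanoyloxy]germacra-4,11(13)-dien-12,6-olide | C=C1C(=O)O[C@H]2/C=C(/C)[C@H](OC(C)=O)C[C@H]3O[C@@]3(C)C[C@H](OC(=O)[C@H](C)CC)[C@H]12 | target

**Step count and risks**

Total step count: 21. Longest linear sequence: 19 steps (steps 3–21, from but-3-yn-1-ol); steps 1–2 make fragment 4.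

Steps most likely to fail:

(a) Step 17, the key closure. What may go wrong: attack on the wrong face of C7 or reaction through an isomerized allylchromium (poor facial or syn/anti selectivity), reductive 1,4-elimination of the C8 silyloxy group, or intermolecular coupling instead of cyclization. The fallback sets out from hydroxy enal 22, skips the bromide, and comes back at lactone 26. Palladium-catalysed umpolung of the allylic alcohol (Pd(OAc)2 and Ph3P as catalyst, Et3B, THF, high dilution) should generate the π-allylpalladium species and transfer it to boron, giving the allyldiethylborane F1. F1 should add to the C6 aldehyde through a closed chair (intramolecular allylboration, γ-attack at C7), and the resulting borinate of 25 should lactonize on mild acidic work-up to 26.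

(b) Step 21, the Mitsunobu inversion. What may go wrong: elimination towards C7 or C9 instead of substitution, or no displacement at the hindered ring alcohol with a weakly acidic aliphatic acid. The fallback sets out from alcohol 29 and comes back at target 31. A Mitsunobu reaction with the more acidic chloroacetic acid (Ph3P, DIAD, toluene) should give the inverted (8S)-chloroacetate F2. Thiourea and NaHCO3 in ethanol should remove the chloroacetyl group and leave the C3 acetate, giving the (8S)-alcohol F3. Carbodiimide esterification of F3 with acid 30 (EDC·HCl, DMAP, CH2Cl2) then proceeds with retention and should give 31.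

(c) Step 12, the hydroalumination–hydroxymethylation. What may go wrong: isomerization of the aluminium allenolate with loss of the alkene geometry, or 1,2-reduction of the ester. The fallback sets out from ynoate 17 and comes back at hydroxymethyl enoate 19. Hydrostannation with Bu3SnH and catalytic Pd(PPh3)4 (zerovalent palladium, THF, 0 °C) should add H to C7 and tin to C11 in a syn fashion to give the α-stannyl enoate F4. Iododestannylation (I2, CH2Cl2, 0 °C) with retention should give the α-iodo enoate F5. Stille coupling of F5 with (tributylstannyl)methanol (Pd(PPh3)4, dioxane, 80 °C) should give 19.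

**Further compounds**

F1 | step 17 | methyl (2Z,4R,6S,7R,9R,10Z)-4-(tert-butyldimethylsilyloxy)-2-[(diethylboranyl)methyl]-6,7-epoxy-9-(4-methoxybenzyloxy)-6,10-dimethyl-12-oxododeca-2,10-dienoate | O=C/C=C(/C)[C@H](OCc1ccc(OC)cc1)C[C@H]2O[C@@]2(C)C[C@@H](O[Si](C)(C)C(C)(C)C)/C=C(/CB(CC)CC)C(=O)OC
F2 | step 21 | (1R,3R,6S,7S,8S,10S,4Z)-3-acetoxy-8-(chloroacetoxy)-1,10-epoxygermacra-4,11(13)-dien-12,6-olide | C=C1C(=O)O[C@H]2/C=C(/C)[C@H](OC(C)=O)C[C@H]3O[C@@]3(C)C[C@H](OC(=O)CCl)[C@H]12
F3 | step 21 | (1R,3R,6S,7S,8S,10S,4Z)-3-acetoxy-1,10-epoxy-8-hydroxygermacra-4,11(13)-dien-12,6-olide | C=C1C(=O)O[C@H]2/C=C(/C)[C@H](OC(C)=O)C[C@H]3O[C@@]3(C)C[C@H](O)[C@H]12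
F4 | step 12 | methyl (2E,4R,6Z,9R,10Z)-4,12-bis(tert-butyldimethylsilyloxy)-9-(4-methoxybenzyloxy)-6,10-dimethyl-2-(tributylstannyl)dodeca-2,6,10-trienoate | CC(C)(C)[Si](C)(C)OC/C=C(/C)[C@H](OCc1ccc(OC)cc1)C/C=C(/C)C[C@@H](O[Si](C)(C)C(C)(C)C)/C=C(/[Sn](CCCC)(CCCC)CCCC)C(=O)OC
F5 | step 12 | methyl (2E,4R,6Z,9R,10Z)-4,12-bis(tert-butyldimethylsilyloxy)-2-iodo-9-(4-methoxybenzyloxy)-6,10-dimethyldodeca-2,6,10-trienoate | CC(C)(C)[Si](C)(C)OC/C=C(/C)[C@H](OCc1ccc(OC)cc1)C/C=C(/C)C[C@@H](O[Si](C)(C)C(C)(C)C)/C=C(/I)C(=O)OC
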